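**Strategy.** Numbering: C1–C5 and C10 form ring A (C4 bears the methylidene), C5–C10 form ring B, C11 is the benzylic CH2. The route cuts C5–C10 and C8–C9 at once. The feature used is that the C5–C10 bond is common to both rings and that ring B holds four adjacent stereocentres (C8, C9, C10, C5) exactly where the ends of a C5–C8 diene meet a C9=C10 alkene. One thermal intramolecular Diels–Alder reaction closes both rings and sets all four centres. Its precursor is an acyclic trienal: a (Z)-2,3-dimethyl enal joined through C1–C3 and an (R)-silyloxy carbinol (C4) to an (E,E)-diene.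

Key step: step 7

Remarks: β denotes the face of the bicycle that carries the C10 methyl group, α the opposite face. The carbinol carbon C11 in 16–18 is expected as a mixture of epimers; this is of no consequence because the centre is removed in step 12.

**Step 1**
Reactants: 1 ethyl 2-methyl-3-oxobutanoate (ethyl 2-methylacetoacetate)
Product: 2 ethyl (2Z)-2-methyl-3-(trifluoromethanesulfonyloxy)but-2-enoate (triflate oxygen cis to the ester)
Conditions: Tf2O, aq LiOH, PhMe, 5 °C
Reagents that add atoms: trifluoromethanesulfonic anhydride, O=S(=O)(OS(=O)(=O)C(F)(F)F)C(F)(F)F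
Why: Chelation-controlled enol triflation: the lithium enolate of the β-keto ester is held as a chelate with the enolate oxygen cis to the ester carbonyl, so O-sulfonylation should give the (Z)-triflate, whose geometry later becomes that of the C9=C10 dienophile.

**Step 2**
Reactants: 3 (2E,4E)-hexa-2,4-dienal (sorbaldehyde)
Product: 5 (4R,5E,7E)-nona-1,5,7-trien-4-ol, via borinate ester 4 (not isolated)
Conditions: (+)-Ipc2BOMe [from (−)-α-pinene], allylmagnesium bromide, Et2O, −78 °C → rt; then 3, −78 °C; NaOH, H2O2
Reagents that add atoms: allylmagnesium bromide, C=CC[Mg]Br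
Why: Brown asymmetric allylboration: allyl is transferred 1,2 through a closed chair transition state, and the reagent antipode derived from (−)-α-pinene should attack the re face of the dienal carbonyl, which sets C4 as R.

**Step 3**
Reactants: 5 (4R,5E,7E)-nona-1,5,7-trien-4-ol
Product: 6 (4R,5E,7E)-4-(tert-butyldimethylsilyloxy)nona-1,5,7-triene
Conditions: TBSCl, imidazole, DMF, rt
Reagents that add atoms: tert-butyldimethylsilyl chloride, CC(C)(C)[Si](C)(C)Cl
Why: Standard silylation of a secondary alcohol under basic conditions, which avoids ionisation of the acid-sensitive dienyl carbinol and leaves C4 untouched.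

**Step 4**
Reactants: 6 (4R,5E,7E)-4-(tert-butyldimethylsilyloxy)nona-1,5,7-triene; 2 ethyl (2Z)-2-methyl-3-(trifluoromethanesulfonyloxy)but-2-enoate
Product: 8 ethyl (2Z,7R,8E,10E)-7-(tert-butyldimethylsilyloxy)-2,3-dimethyldodeca-2,8,10-trienoate, via B-alkyl-9-BBN 7 (not isolated)
Conditions: 9-BBN-H, THF, 0 °C → rt; then 2, PdCl2(dppf), AsPh3, Cs2CO3, DMF–H2O, rt
Reagents that add atoms: none
Why: 9-BBN-H hydroborates the monosubstituted alkene in preference to the internal conjugated diene and places boron on C1, and the B-alkyl Suzuki–Miyaura coupling then proceeds with retention at the electron-poor vinyl triflate, so that C1 ends cis to the ester in the fully substituted (Z)-enoate.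

**Step 5**
Reactants: 8 ethyl (2Z,7R,8E,10E)-7-(tert-butyldimethylsilyloxy)-2,3-dimethyldodeca-2,8,10-trienoate
Product: 9 (2Z,7R,8E,10E)-7-(tert-butyldimethylsilyloxy)-2,3-dimethyldodeca-2,8,10-trien-1-ol
Conditions: iBu2AlH, CH2Cl2, −78 → 0 °C; aq potassium sodium tartrate
Reagents that add atoms: none
Why: 1,2-Reduction of a conjugated ester to the allylic alcohol with an aluminium hydride; the silyl ether, the diene and the alkene geometry are not affected.

**Step 6**
Reactants: 9 (2Z,7R,8E,10E)-7-(tert-butyldimethylsilyloxy)-2,3-dimethyldodeca-2,8,10-trien-1-ol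
Product: 10 (2Z,7R,8E,10E)-7-(tert-butyldimethylsilyloxy)-2,3-dimethyldodeca-2,8,10-trienal
Conditions: MnO2 (activated, excess), CH2Cl2, rt
Reagents that add atoms: none
Why: Allylic oxidation with MnO2 under neutral conditions should stop at the enal and avoid acid- or base-promoted Z-to-E isomerisation of the tetrasubstituted alkene.

**Step 7**
Reactants: 10 (2Z,7R,8E,10E)-7-(tert-butyldimethylsilyloxy)-2,3-dimethyldodeca-2,8,10-trienal
Product: 11 trans-fused Δ6-octalin aldehyde: 4α-(tert-butyldimethylsilyloxy) (4R), 5α-H, 8β-methyl, 9β-methyl, 9α-formyl, 10β-methyl, C6=C7 alkene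
Conditions: PhMe (0.01 M), BHT (cat.), base-washed sealed tube, 170 °C
Reagents that add atoms: none
Why: A concerted, thermally allowed [4+2] cycloaddition, suprafacial on both partners, joins C5 to C10 and C8 to C9; the closest known reaction type is the thermal intramolecular Diels–Alder reaction of 1,7,9-decatrienes that carry an α-methyl enal as dienophile. Ring B is closed by the cycloaddition itself as the new cyclohexene (C5–C6=C7–C8–C9–C10), and ring A is closed in the same event as a six-membered carbocycle when the C1–C4 tether, folded chair-like, brings C10 onto C5. The Z geometry of the enal (C1 cis to the formyl group) fixes the C9 and C10 methyls cis, and the E,E geometry of the diene places C4 and the C8 methyl on one face of ring B. The relation between these two pairs (C8 methyl cis to the C9 methyl, trans ring fusion at C5/C10) follows from the exo-formyl transition state, which α-methyl enals generally prefer. The absolute sense comes from C4: the (R)-silyloxy group should sit equatorial on the chair tether, because the axial alternative clashes 1,3-diaxially with the C10 methyl, so only one diene face reacts. The step therefore needs exo (trans-fused) over endo (cis-fused) selectivity and diene facial selectivity, secured by the α-methyl group of the enal and by the C4 stereocentre, while dilution, BHT and acid-free glass should suppress polymerisation and Z-to-E isomerisation of the enal.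

**Step 8**
Reactants: 11 trans-fused Δ6-octalin aldehyde
Product: 12 trans-decalin aldehyde: 4α-(tert-butyldimethylsilyloxy), 5α-H, 8β-methyl, 9β-methyl, 9α-formyl, 10β-methyl
Conditions: H2 (1 atm), 5% Pt/C, EtOAc, rt
Reagents that add atoms: none
Why: Heterogeneous hydrogenation of the cis-disubstituted C6=C7 alkene creates no stereocentre; platinum is preferred to palladium to limit double-bond migration toward C8, and the hindered aldehyde without α-hydrogen should survive.

**Step 9**
Reactants: 13 methyl 4-hydroxy-3-iodobenzoate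
Product: 14 methyl 3-iodo-4-(methoxymethoxy)benzoate
Conditions: MOMCl, iPr2NEt, CH2Cl2, 0 °C → rt
Reagents that add atoms: chloromethyl methyl ether, COCCl
Why: O-Alkylation of the phenol (acetal protection) removes the acidic proton before magnesiation and gives a group that is cleaved later by acid at a stage where no alkene is present.

**Step 10**
Reactants: 14 methyl 3-iodo-4-(methoxymethoxy)benzoate; 12 trans-decalin aldehyde
Product: 16 methyl 3-[hydroxy(decalin-9α-yl)methyl]-4-(methoxymethoxy)benzoate (decalin unit as in 12; C11 epimers), via arylmagnesium chloride 15 (not isolated)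
Conditions: 14, iPrMgCl·LiCl, THF, −40 °C; then LaCl3·2LiCl, 12, −40 → 0 °C; aq NH4Cl
Reagents that add atoms: none
Why: Iodine–magnesium exchange with iPrMgCl·LiCl at low temperature tolerates the methyl ester, and the resulting aryl Grignard reagent, assisted by the oxophilic lanthanum salt, should add 1,2 to the non-enolisable neopentyl aldehyde (Grignard addition).

**Step 11**
Reactants: 16 methyl 3-[hydroxy(decalin-9α-yl)methyl]-4-(methoxymethoxy)benzoate
Product: 18 O-[aryl(decalin-9α-yl)methyl] S-methyl dithiocarbonate (xanthate of 16), via sodium xanthate 17 (not isolated)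
Conditions: NaN(SiMe3)2, THF, −78 °C; CS2, −78 → 0 °C; MeI, 0 °C → rt
Reagents that add atoms: carbon disulfide, S=C=S; iodomethane, CI
Why: Xanthate formation (alkoxide addition to CS2, then S-methylation) works on hindered alkoxides because CS2 is small, and the xanthate cannot undergo Chugaev elimination since C9 carries no hydrogen.

**Step 12**
Reactants: 18 O-[aryl(decalin-9α-yl)methyl] S-methyl dithiocarbonate
Product: 19 methyl 3-{[4α-(tert-butyldimethylsilyloxy)-8β,9β,10β-trimethyl-5α-H-trans-decalin-9α-yl]methyl}-4-(methoxymethoxy)benzoate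
Conditions: Bu3SnH, AIBN (cat.), PhMe, 85 °C
Reagents that add atoms: none
Why: Barton–McCombie deoxygenation: the stannyl radical adds to the thiocarbonyl, β-scission releases a benzylic C11 radical that takes hydrogen from Bu3SnH, and the radical (non-cationic) pathway avoids 1,2-shifts from the quaternary C9.

**Step 13**
Reactants: 19 silyl- and MOM-protected arylmethyl decalin
Product: 20 methyl 4-hydroxy-3-{[4α-hydroxy-8β,9β,10β-trimethyl-5α-H-trans-decalin-9α-yl]methyl}benzoate
Conditions: HCl (1.25 M in MeOH), MeOH, rt → 40 °C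
Reagents that add atoms: none
Why: Acid-catalysed methanolysis cleaves the aryl MOM acetal and the secondary silyl ether in one operation; the molecule has no alkene at this stage, and the methyl ester is inert in methanol.

**Step 14**
Reactants: 20 methyl 4-hydroxy-3-{[4α-hydroxy-8β,9β,10β-trimethyl-5α-H-trans-decalin-9α-yl]methyl}benzoate
Product: 21 methyl 4-hydroxy-3-{[8β,9β,10β-trimethyl-4-oxo-5α-H-trans-decalin-9α-yl]methyl}benzoate
Conditions: Dess–Martin periodinane, NaHCO3, CH2Cl2, 0 °C → rt
Reagents that add atoms: none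
Why: Dess–Martin oxidation of the secondary alcohol under buffered, near-neutral conditions should leave the electron-poor phenol (para ester) alone and should not epimerise C5, now α to the ketone.

**Step 15**
Reactants: 21 methyl 4-hydroxy-3-{[8β,9β,10β-trimethyl-4-oxo-5α-H-trans-decalin-9α-yl]methyl}benzoate
Product: 22 methyl 4-hydroxy-3-{[8β,9β,10β-trimethyl-4-methylidene-5α-H-trans-decalin-9α-yl]methyl}benzoate (CNP0169318.1; 5S,8S,9R,10S in the numbering used here)
Conditions: Zn, CH2Br2, TiCl4, THF, 0–5 °C (reagent); then 21, CH2Cl2, rt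
Reagents that add atoms: dibromomethane, BrCBr
Why: Takai–Lombardo methylenation: the non-basic zinc–titanium methylene reagent olefinates ketones but not esters, so the C4 carbonyl should become the methylidene without enolisation toward the epimerisable C5 and without attack on the benzoate, an excess of reagent covering the free phenol.

**Compound list**

1 | ethyl 2-methyl-3-oxobutanoate | CCOC(=O)C(C)C(C)=O | starting material
2 | ethyl (2Z)-2-methyl-3-(trifluoromethanesulfonyloxy)but-2-enoate | C/C(OS(=O)(=O)C(F)(F)F)=C(\C)C(=O)OCC | intermediate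
3 | (2E,4E)-hexa-2,4-dienal | C/C=C/C=C/C=O | starting material
4 | (4R,5E,7E)-nona-1,5,7-trien-4-yl diisopinocampheylborinate (not isolated) | B([C@H]1C[C@H]2C[C@H](C2(C)C)[C@@H]1C)([C@H]1C[C@H]2C[C@H](C2(C)C)[C@@H]1C)O[C@H](CC=C)/C=C/C=C/C | intermediate
5 | (4R,5E,7E)-nona-1,5,7-trien-4-ol | O[C@H](CC=C)/C=C/C=C/C | intermediate
6 | (4R,5E,7E)-4-(tert-butyldimethylsilyloxy)nona-1,5,7-triene | CC(C)(C)[Si](C)(C)O[C@H](CC=C)/C=C/C=C/C | intermediate
7 | 9-[(4R,5E,7E)-4-(tert-butyldimethylsilyloxy)nona-5,7-dien-1-yl]-9-borabicyclo[3.3.1]nonane (not isolated) | CC(C)(C)[Si](C)(C)O[C@H](CCCB1C2CCCC1CCC2)/C=C/C=C/C | intermediate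
8 | ethyl (2Z,7R,8E,10E)-7-(tert-butyldimethylsilyloxy)-2,3-dimethyldodeca-2,8,10-trienoate | CC(C)(C)[Si](C)(C)O[C@H](CCC/C(C)=C(C)\C(=O)OCC)/C=C/C=C/C | intermediate
9 | (2Z,7R,8E,10E)-7-(tert-butyldimethylsilyloxy)-2,3-dimethyldodeca-2,8,10-trien-1-ol | CC(C)(C)[Si](C)(C)O[C@H](CCC/C(C)=C(C)\CO)/C=C/C=C/C | intermediate
10 | (2Z,7R,8E,10E)-7-(tert-butyldimethylsilyloxy)-2,3-dimethyldodeca-2,8,10-trienal (Diels–Alder precursor) | CC(C)(C)[Si](C)(C)O[C@H](CCC/C(C)=C(C)\C=O)/C=C/C=C/C | intermediate
11 | trans-fused Δ6-octalin aldehyde (4α-OTBS, 5α-H, 8β-Me, 9β-Me, 9α-CHO, 10β-Me) | CC(C)(C)[Si](C)(C)O[C@@H]1CCC[C@@]2(C)[C@H]1C=C[C@H](C)[C@@]2(C)C=O | intermediate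
12 | trans-decalin aldehyde (C6–C7 saturated, otherwise as 11) | CC(C)(C)[Si](C)(C)O[C@@H]1CCC[C@@]2(C)[C@H]1CC[C@H](C)[C@@]2(C)C=O | intermediate
13 | methyl 4-hydroxy-3-iodobenzoate | COC(=O)c1ccc(O)c(I)c1 | starting material
14 | methyl 3-iodo-4-(methoxymethoxy)benzoate | COCOc1ccc(C(=O)OC)cc1I | intermediate
15 | [5-(methoxycarbonyl)-2-(methoxymethoxy)phenyl]magnesium chloride–lithium chloride (not isolated) | COCOc1ccc(C(=O)OC)cc1[Mg]Cl.[Li+].[Cl-] | intermediate
16 | methyl 3-[hydroxy(decalin-9α-yl)methyl]-4-(methoxymethoxy)benzoate (C11 epimers) | CC(C)(C)[Si](C)(C)O[C@@H]1CCC[C@@]2(C)[C@H]1CC[C@H](C)[C@@]2(C)C(O)c1cc(C(=O)OC)ccc1OCOC | intermediate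
17 | sodium O-[aryl(decalin-9α-yl)methyl] dithiocarbonate (not isolated) | CC(C)(C)[Si](C)(C)O[C@@H]1CCC[C@@]2(C)[C@H]1CC[C@H](C)[C@@]2(C)C(OC(=S)[S-])c1cc(C(=O)OC)ccc1OCOC.[Na+] | intermediate
18 | O-[aryl(decalin-9α-yl)methyl] S-methyl dithiocarbonate | CC(C)(C)[Si](C)(C)O[C@@H]1CCC[C@@]2(C)[C@H]1CC[C@H](C)[C@@]2(C)C(OC(=S)SC)c1cc(C(=O)OC)ccc1OCOC | intermediate
19 | methyl 3-{[4α-(tert-butyldimethylsilyloxy)-8β,9β,10β-trimethyl-trans-decalin-9α-yl]methyl}-4-(methoxymethoxy)benzoate | CC(C)(C)[Si](C)(C)O[C@@H]1CCC[C@@]2(C)[C@H]1CC[C@H](C)[C@@]2(C)Cc1cc(C(=O)OC)ccc1OCOC | intermediate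
20 | methyl 4-hydroxy-3-{[4α-hydroxy-8β,9β,10β-trimethyl-trans-decalin-9α-yl]methyl}benzoate | O[C@@H]1CCC[C@@]2(C)[C@H]1CC[C@H](C)[C@@]2(C)Cc1cc(C(=O)OC)ccc1O | intermediate
21 | methyl 4-hydroxy-3-{[8β,9β,10β-trimethyl-4-oxo-trans-decalin-9α-yl]methyl}benzoate | O=C1CCC[C@@]2(C)[C@H]1CC[C@H](C)[C@@]2(C)Cc1cc(C(=O)OC)ccc1O | intermediate
22 | methyl 4-hydroxy-3-{[8β,9β,10β-trimethyl-4-methylidene-trans-decalin-9α-yl]methyl}benzoate (CNP0169318.1) | C=C1CCC[C@@]2(C)[C@H]1CC[C@H](C)[C@@]2(C)Cc1cc(C(=O)OC)ccc1O | target

**Step count**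

Total step count: 15. Longest linear sequence: 13 steps (steps 2–8 and 10–15, from sorbaldehyde 3); steps 1 and 9 are one-step side branches.

**Steps most likely to fail**

1. Step 7 (cycloaddition). The fully substituted dienophile may react so slowly that, at the temperature needed, the enal loses its Z geometry through its dienol, or the preference for the exo-formyl, trans-fused transition state erodes.

2. Step 10 (aryl addition). Addition to the very hindered aldehyde may be too slow at the temperatures the ester-bearing Grignard reagent tolerates, so the reagent condenses with its own ester while the aldehyde is recovered. The fallback uses a more reactive, ester-free aryllithium and introduces the ester afterwards. It sets out from 12. Commercial 2,4-dibromophenol is protected (MOMCl, iPr2NEt) as 2,4-dibromo-1-(methoxymethoxy)benzene F1. Bromine–lithium exchange with n-BuLi (Et2O, −78 °C), directed to the position ortho to the acetal oxygen, gives 5-bromo-2-(methoxymethoxy)phenyllithium F2. Addition of F2 to 12 at −78 °C should give the bromoaryl carbinol F3. Palladium-catalysed methoxycarbonylation of the aryl bromide (Pd(OAc)2, Xantphos, CO 1 atm, MeOH, Et3N, 70 °C) comes back to the route at 16.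

3. Step 4 (B-alkyl coupling). Transmetalation of the alkylborane onto the hindered, tetrasubstituted vinylpalladium intermediate may be slow, so that base-mediated hydrolysis of the triflate back to the keto ester and β-hydride loss from the alkyl group compete. The fallback replaces the base-dependent boron transmetalation by a Negishi coupling of an alkylzinc reagent. It sets out from 6. Hydroboration with 9-BBN-H and oxidative work-up (NaOH, H2O2) gives (4R,5E,7E)-4-(tert-butyldimethylsilyloxy)nona-5,7-dien-1-ol F4. An Appel reaction (I2, PPh3, imidazole) gives the primary iodide F5. Zinc insertion (Zn dust, LiCl, THF) gives the alkylzinc iodide F6. Coupling of F6 with triflate 2 (Pd(OAc)2, SPhos, THF, rt), again with retention at the alkene, comes back to the route at 8.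

**Further compounds**

F1 | step 10 | 2,4-dibromo-1-(methoxymethoxy)benzene | COCOc1ccc(Br)cc1Br
F2 | step 10 | 5-bromo-2-(methoxymethoxy)phenyllithium | [Li]c1cc(Br)ccc1OCOC
F3 | step 10 | [5-bromo-2-(methoxymethoxy)phenyl](decalin-9α-yl)methanol (decalin unit as in 12; C11 epimers) | CC(C)(C)[Si](C)(C)O[C@@H]1CCC[C@@]2(C)[C@H]1CC[C@H](C)[C@@]2(C)C(O)c1cc(Br)ccc1OCOC
F4 | step 4 | (4R,5E,7E)-4-(tert-butyldimethylsilyloxy)nona-5,7-dien-1-ol | CC(C)(C)[Si](C)(C)O[C@H](CCCO)/C=C/C=C/C
F5 | step 4 | tert-butyl{[(4R,5E,7E)-1-iodonona-5,7-dien-4-yl]oxy}dimethylsilane | CC(C)(C)[Si](C)(C)O[C@H](CCCI)/C=C/C=C/C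
F6 | step 4 | [(4R,5E,7E)-4-(tert-butyldimethylsilyloxy)nona-5,7-dien-1-yl]zinc iodide | CC(C)(C)[Si](C)(C)O[C@H](CCC[Zn]I)/C=C/C=C/C
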